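## Plan

- **Cuts.** The C4 carbinol goes back to the C4 ketone, and C2–H to the C2=C3 bond of a 2-phenyl-4-pyranone. Ring C is then cut in one operation at C4a–C4, C4–C3 and O1–C2 into a ring A 4a-iodo enol, carbon monoxide and phenylacetylene. C4a–I goes back to C4a–H, and the two C8–prenyl bonds to 5-methoxyresorcinol and prenyl bromide.
- **Enabling feature.** In the flavan skeleton (O1, C2, C3, C4, C4a, C5–C8, C8a) C4 is a carbonyl-level carbon between C4a and C3, and O1 is an enol oxygen on C8a, so ring C at the pyranone level equals vinyl iodide + CO + terminal alkyne. In ring A, C4a lies between the one free enol oxygen (on C8a) and the methylated C5 oxygen, and the diprenyl enol offers only one kind of carbon to an iodinating agent.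
- **Forward order.** Ring A is dearomatised by twofold C-prenylation at C8 and iodinated at C4a. Ring C (the pyran) is then closed by the three-component carbonylative annulation, and two reductions finish the synthesis.
- **Stereochemistry.** C2 (S) comes from a ligand-controlled copper hydride 1,4-reduction of the pyranone. C4 (S) comes from substrate-controlled hydride addition to the C4 ketone, trans to the C2 phenyl.

Key step: step 3

Remark 1: compounds 4, 5, 8 and 9 are vinylogous acids drawn as the C8a enol; the tautomer with the enol at C7 is the same compound.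
Remark 2 (assumption): with (S)-DTBM-SEGPHOS the copper hydride is taken to add to the C2 face that gives the 2S product; should the first run show the opposite sense, the (R)-ligand is used under the same conditions.

## Route

Step 1
Reactants: 1 5-methoxyresorcinol (5-methoxybenzene-1,3-diol); 2 prenyl bromide (1-bromo-3-methylbut-2-ene, 2.1 equiv)
Product: 4 5-hydroxy-3-methoxy-6,6-bis(3-methylbut-2-en-1-yl)cyclohexa-2,4-dien-1-one, via 2-prenyl-5-methoxyresorcinol 3 (not isolated)
Conditions: KOH (3 equiv), H2O, 0 °C to rt; then HCl to pH 3; acid fraction taken into aq. NaHCO3 and re-acidified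
Reagents that add atoms: none
Why: Dearomative C-alkylation of a phloroglucinol-type phenolate with an allylic bromide (the reaction type that gives gem-diprenyl triketones from acylphloroglucinols): in water the dianion of 1 is alkylated at carbon, the position between the two phenolate oxygens giving 3 and then reacting a second time at the same carbon with loss of aromaticity, and the vinylogous acid 4 so formed is far more acidic than the phenolic regioisomers and O-prenyl ethers and is parted from them through aqueous NaHCO3; no stereocentre is formed.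

Step 2
Reactants: 4 5-hydroxy-3-methoxy-6,6-bis(3-methylbut-2-en-1-yl)cyclohexa-2,4-dien-1-one
Product: 5 5-hydroxy-4-iodo-3-methoxy-6,6-bis(3-methylbut-2-en-1-yl)cyclohexa-2,4-dien-1-one
Conditions: NIS (1.0 equiv), MeCN, −20 to 0 °C, dark
Reagents that add atoms: N-iodosuccinimide, O=C1CCC(=O)N1I
Why: Electrophilic iodination of a vinylogous acid (as known for cyclic 1,3-dione enols): the enol carbon C4a is far more nucleophilic than the isolated prenyl alkenes, the two tautomers of 4 interchange C4a and C6 so that only one mono-iodide can form, and one equivalent of NIS at low temperature should hold back di-iodination and iodocyclisation onto the prenyl groups.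

Step 3
Reactants: 5 5-hydroxy-4-iodo-3-methoxy-6,6-bis(3-methylbut-2-en-1-yl)cyclohexa-2,4-dien-1-one; 6 carbon monoxide (5 bar); 7 phenylacetylene (1.5 equiv)
Product: 10 5-methoxy-8,8-bis(3-methylbut-2-en-1-yl)-2-phenyl-4H-chromene-4,7(8H)-dione, via C4a ynone 8 (not isolated), via enaminone 9 (not isolated)
Conditions: PdCl2(PPh3)2 (5 mol %), CO (5 bar), Et2NH (5 equiv), DMF, 60 °C
Reagents that add atoms: none
Why: Proposed new method: zerovalent palladium, formed in the flask from the divalent precatalyst PdCl2(PPh3)2, should insert into the C4a–I bond of the diethylammonium enolate of 5, take up CO to give the acylpalladium species (C4a–C4 bond) and couple it with the amine-activated terminal alkyne to release ynone 8 (C4–C3 bond). Et2NH then adds to the ynone to give enaminone 9, and the enol oxygen on C8a displaces the amine at the phenyl-bearing carbon by addition–elimination (O1–C2 bond), which closes ring C, the 4-pyranone, in a net 6-endo mode with respect to the former alkyne. The closest known reaction type is the PdCl2(PPh3)2/Et2NH carbonylative annulation of 2-iodophenols with terminal alkynes to flavones, and oxidative addition into alpha-iodo enones is routine in cross-coupling; new is only the cyclic iodo vinylogous acid in the place of the iodophenol. No stereocentre is formed. The step needs carbonylation to outrun direct alkynylation (CO pressure, no copper co-catalyst), 6-endo closure instead of 5-exo closure to a benzylidene furanone (secured by the secondary amine through 9), and closure through one oxygen only, which the substrate secures because the C5 oxygen is methylated and the C7 oxygen cannot reach C2; the limited amount of Et2NH and the moderate temperature are meant to spare the C5 vinylogous methyl ester from amine exchange.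

Step 4
Reactants: 10 5-methoxy-8,8-bis(3-methylbut-2-en-1-yl)-2-phenyl-4H-chromene-4,7(8H)-dione
Product: 12 (2S)-5-methoxy-8,8-bis(3-methylbut-2-en-1-yl)-2-phenyl-2,3-dihydro-4H-chromene-4,7(8H)-dione, via silyl enol ether 11 (not isolated)
Conditions: Cu(OAc)2 (5 mol %), (S)-DTBM-SEGPHOS (5.5 mol %), (MeO)2MeSiH (3 equiv), toluene, 0 °C to rt, no alcohol additive; then AcOH/NaOAc buffer (pH 4), THF–H2O, 0 °C
Reagents that add atoms: none
Why: Asymmetric copper hydride 1,4-reduction (conjugate hydrosilylation, as established for chromones and beta,beta-disubstituted enones): the monovalent copper hydride generated from Cu(OAc)2, the bisphosphine and the silane delivers hydride to C2 of the C2=C3–C4=O enone from the face left open by the ligand, which sets C2 as S, and the copper enolate is captured as silyl enol ether 11 so that C2 is shielded from retro-oxa-Michael ring opening until the buffered hydrolysis, while the unconjugated prenyl alkenes do not react.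

Step 5
Reactants: 12 (2S)-5-methoxy-8,8-bis(3-methylbut-2-en-1-yl)-2-phenyl-2,3-dihydro-4H-chromene-4,7(8H)-dione
Product: 13 (2S,4S)-4-hydroxy-5-methoxy-8,8-bis(3-methylbut-2-en-1-yl)-2-phenyl-3,4-dihydro-2H-chromen-7(8H)-one (pongaflavanol)
Conditions: NaBH4 (1.1 equiv), CeCl3·7H2O (1.1 equiv), MeOH–THF, −78 to −40 °C; pH 7 phosphate buffer quench
Reagents that add atoms: none
Why: Luche 1,2-reduction: hydride should add to the C4 carbonyl, which is flanked by a methylene whereas the C7 carbonyl is screened by the quaternary C8 and deactivated by two conjugated oxygen donors, and it enters along the pseudo-axial path of the half-chair that carries the C2 phenyl pseudo-equatorial, so the new hydroxyl comes out pseudo-equatorial and cis to phenyl (4S, substrate control, as in NaBH4 reductions of flavanones).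

## Compound list

1 | 5-methoxyresorcinol (5-methoxybenzene-1,3-diol) | COc1cc(O)cc(O)c1 | starting material
2 | prenyl bromide (1-bromo-3-methylbut-2-ene) | CC(C)=CCBr | starting material
3 | 5-methoxy-2-(3-methylbut-2-en-1-yl)benzene-1,3-diol (2-prenyl-5-methoxyresorcinol) | COc1cc(O)c(CC=C(C)C)c(O)c1 | intermediate (not isolated)
4 | 5-hydroxy-3-methoxy-6,6-bis(3-methylbut-2-en-1-yl)cyclohexa-2,4-dien-1-one (flavan numbering: C7 ketone, C5 OMe, C8a enol OH, C8 diprenyl, C4a–H) | COC1=CC(=O)C(CC=C(C)C)(CC=C(C)C)C(O)=C1 | intermediate
5 | 5-hydroxy-4-iodo-3-methoxy-6,6-bis(3-methylbut-2-en-1-yl)cyclohexa-2,4-dien-1-one (iodine on C4a) | COC1=CC(=O)C(CC=C(C)C)(CC=C(C)C)C(O)=C1I | intermediate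
6 | carbon monoxide | [C-]#[O+] | starting material
7 | phenylacetylene | C#Cc1ccccc1 | starting material
8 | 5-hydroxy-3-methoxy-6,6-bis(3-methylbut-2-en-1-yl)-4-(3-phenylprop-2-ynoyl)cyclohexa-2,4-dien-1-one (C4a ynone) | COC1=CC(=O)C(CC=C(C)C)(CC=C(C)C)C(O)=C1C(=O)C#Cc1ccccc1 | intermediate (not isolated)
9 | 4-[(2E)-3-(diethylamino)-3-phenylprop-2-enoyl]-5-hydroxy-3-methoxy-6,6-bis(3-methylbut-2-en-1-yl)cyclohexa-2,4-dien-1-one (enaminone; E drawn, the push–pull double bond isomerises freely) | COC1=CC(=O)C(CC=C(C)C)(CC=C(C)C)C(O)=C1C(=O)/C=C(/N(CC)CC)c1ccccc1 | intermediate (not isolated)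
10 | 5-methoxy-8,8-bis(3-methylbut-2-en-1-yl)-2-phenyl-4H-chromene-4,7(8H)-dione | COC1=CC(=O)C(CC=C(C)C)(CC=C(C)C)C2=C1C(=O)C=C(c1ccccc1)O2 | intermediate
11 | (2S)-4-{[dimethoxy(methyl)silyl]oxy}-5-methoxy-8,8-bis(3-methylbut-2-en-1-yl)-2-phenyl-2H-chromen-7(8H)-one | COC1=CC(=O)C(CC=C(C)C)(CC=C(C)C)C2=C1C(O[Si](C)(OC)OC)=C[C@@H](c1ccccc1)O2 | intermediate (not isolated)
12 | (2S)-5-methoxy-8,8-bis(3-methylbut-2-en-1-yl)-2-phenyl-2,3-dihydro-4H-chromene-4,7(8H)-dione | COC1=CC(=O)C(CC=C(C)C)(CC=C(C)C)C2=C1C(=O)C[C@@H](c1ccccc1)O2 | intermediate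
13 | (2S,4S)-4-hydroxy-5-methoxy-8,8-bis(3-methylbut-2-en-1-yl)-2-phenyl-3,4-dihydro-2H-chromen-7(8H)-one (pongaflavanol, 2,4-cis) | COC1=CC(=O)C(CC=C(C)C)(CC=C(C)C)C2=C1[C@@H](O)C[C@@H](c1ccccc1)O2 | target

## Count and risks

Total step count: 5. Longest linear sequence: 5 steps (1 to 4 to 5 to 10 to 12 to 13).

**Step 3 (carbonylative annulation).** Oxidative addition into the electron-rich iodo enolate may be slow. Reductive loss of iodine, capture of the acylpalladium species by Et2NH as an amide, alkynylation without CO uptake followed by furan closure, or amine exchange at the C5 methoxy group could then take over.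
Fallback (known chemistry), setting out from 4 and coming back at 10:
- 4 is C-acetylated at C4a with acetic acid, dicyclohexylcarbodiimide and 4-(dimethylamino)pyridine in CH2Cl2 (enol ester formation, then O-to-C acyl shift, the standard entry to 2-acyl cyclic 1,3-diones). This gives 4-acetyl-5-hydroxy-3-methoxy-6,6-bis(3-methylbut-2-en-1-yl)cyclohexa-2,4-dien-1-one F1.
- Claisen–Schmidt condensation of F1 with benzaldehyde (KOH, EtOH–H2O, rt) gives the chalcone 5-hydroxy-3-methoxy-6,6-bis(3-methylbut-2-en-1-yl)-4-[(2E)-3-phenylprop-2-enoyl]cyclohexa-2,4-dien-1-one F2.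
- Oxidative cyclisation of F2 with catalytic I2 in DMSO at 100 °C (the usual 2'-hydroxychalcone-to-flavone protocol) closes ring C through the C8a oxygen and gives 10. Steps 4 and 5 follow unchanged.

**Step 1 (gem-diprenylation).** Site selectivity may be poor: attack at the two carbons between hydroxyl and methoxyl, O-prenylation, or alkylation stopping at one or running on to three prenyl groups would leave the gem-diprenyl enol as a minor component.
Fallback, setting out from 2 and coming back at 4; the quaternary carbon is built on a pyranone whose nucleophilic carbon is C3, and ring A is formed afterwards: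
- 4-Hydroxy-6-methyl-2H-pyran-2-one F3 (purchased) is prenylated twice at C3 with 2 under Pd(PPh3)4 catalysis (Tsuji–Trost conditions, Et3N, THF). O-prenyl ethers are re-ionised by zerovalent palladium and funnel to carbon. The product is 6-methyl-3,3-bis(3-methylbut-2-en-1-yl)-2H-pyran-2,4(3H)-dione F4.
- NaOMe in MeOH opens the enol lactone to methyl 2,2-bis(3-methylbut-2-en-1-yl)-3,5-dioxohexanoate F5.
- The dianion of F5 (LiN(iPr)2, THF, −78 °C to rt) closes by intramolecular Claisen condensation of the terminal methyl carbon onto the ester, giving 2,2-bis(3-methylbut-2-en-1-yl)cyclohexane-1,3,5-trione F6.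
- Acid-catalysed enol etherification of F6 (MeOH, catalytic camphorsulfonic acid, rt) takes place at the unhindered C5 carbonyl, remote from the quaternary carbon, as with 4,4-dialkylcyclohexane-1,3-diones, and gives 4.

**Step 4 (asymmetric 1,4-reduction).** Facial selectivity at C2 may be insufficient, hydride may be delivered to the ring A vinylogous ester instead, or the C2 configuration may be lost by retro-oxa-Michael opening of the enolate before it is silylated.
Fallback, setting out from 10 and coming back at 13; resolution replaces asymmetric catalysis: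
- 10 is reduced in the conjugate sense with LiBH(s-Bu)3 (1.05 equiv, THF, −78 °C, buffered quench), as known for chromones, to racemic 5-methoxy-8,8-bis(3-methylbut-2-en-1-yl)-2-phenyl-2,3-dihydro-4H-chromene-4,7(8H)-dione F7.
- Reduction of F7 under the conditions of step 5 gives the racemic cis alcohol, that is 13 together with its enantiomer (2R,4R)-4-hydroxy-5-methoxy-8,8-bis(3-methylbut-2-en-1-yl)-2-phenyl-3,4-dihydro-2H-chromen-7(8H)-one F8.
- Lipase-catalysed acetylation (Pseudomonas lipase, vinyl acetate, tert-butyl methyl ether, rt) should, by the usual enantiopreference of lipases for secondary alcohols, convert the 4R alcohol into (2R,4R)-5-methoxy-8,8-bis(3-methylbut-2-en-1-yl)-7-oxo-2-phenyl-3,4,7,8-tetrahydro-2H-chromen-4-yl acetate F9. This leaves 13, which is separated by chromatography.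

## Further compounds

F1 | step 3 | 4-acetyl-5-hydroxy-3-methoxy-6,6-bis(3-methylbut-2-en-1-yl)cyclohexa-2,4-dien-1-one | COC1=CC(=O)C(CC=C(C)C)(CC=C(C)C)C(O)=C1C(C)=O
F2 | step 3 | 5-hydroxy-3-methoxy-6,6-bis(3-methylbut-2-en-1-yl)-4-[(2E)-3-phenylprop-2-enoyl]cyclohexa-2,4-dien-1-one | COC1=CC(=O)C(CC=C(C)C)(CC=C(C)C)C(O)=C1C(=O)/C=C/c1ccccc1
F3 | step 1 | 4-hydroxy-6-methyl-2H-pyran-2-one (purchased) | CC1=CC(O)=CC(=O)O1
F4 | step 1 | 6-methyl-3,3-bis(3-methylbut-2-en-1-yl)-2H-pyran-2,4(3H)-dione | CC1=CC(=O)C(CC=C(C)C)(CC=C(C)C)C(=O)O1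
F5 | step 1 | methyl 2,2-bis(3-methylbut-2-en-1-yl)-3,5-dioxohexanoate | COC(=O)C(CC=C(C)C)(CC=C(C)C)C(=O)CC(C)=O
F6 | step 1 | 2,2-bis(3-methylbut-2-en-1-yl)cyclohexane-1,3,5-trione | O=C1CC(=O)C(CC=C(C)C)(CC=C(C)C)C(=O)C1
F7 | step 4 | racemic 5-methoxy-8,8-bis(3-methylbut-2-en-1-yl)-2-phenyl-2,3-dihydro-4H-chromene-4,7(8H)-dione | COC1=CC(=O)C(CC=C(C)C)(CC=C(C)C)C2=C1C(=O)CC(c1ccccc1)O2
F8 | step 4 | (2R,4R)-4-hydroxy-5-methoxy-8,8-bis(3-methylbut-2-en-1-yl)-2-phenyl-3,4-dihydro-2H-chromen-7(8H)-one | COC1=CC(=O)C(CC=C(C)C)(CC=C(C)C)C2=C1[C@H](O)C[C@H](c1ccccc1)O2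
F9 | step 4 | (2R,4R)-5-methoxy-8,8-bis(3-methylbut-2-en-1-yl)-7-oxo-2-phenyl-3,4,7,8-tetrahydro-2H-chromen-4-yl acetate | COC1=CC(=O)C(CC=C(C)C)(CC=C(C)C)C2=C1[C@H](OC(C)=O)C[C@H](c1ccccc1)O2
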